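**Strategy**

Ring A (C3a, C4, C5, C6, C7, C7a) is a resorcinol: C3a, which carries C3, lies between the oxygen-bearing C4 and C7a, and the benzofuran sits on C6, meta to both. A vinylketene and a siloxyalkyne give exactly this pattern, so ring A is disconnected into a 3-(benzofuran-2-yl)cyclobutenone and an enantiopure triisopropylsiloxyalkyne that already holds C2 and C3. Heating the two forms C3a–C4, C7–C7a and C4–C5 and aromatises ring A under neutral conditions that leave C3 untouched. Every phenol travels as a silyl ether, so one fluoride-then-acid operation unmasks the polyphenol, ionises C2–O and closes the trans-dihydrobenzofuran.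

Key step: step 9

Assumption: (S,S)-ProPhenol is taken to deliver the (R)-propargylic alcohol in step 1; should Mosher analysis show the opposite sense, the mirror-image ligand is used and nothing else changes.
Assumption: the two silyloxybenzaldehydes, benzofuran-6-ol and 3-ethoxycyclobut-2-en-1-one are taken as catalogue compounds (each aldehyde is otherwise one silylation away from the hydroxybenzaldehyde).

Abbreviations: TBS = tert-butyldimethylsilyl, TBSO = tert-butyldimethylsilyloxy, TIPS = triisopropylsilyl, TIPSO = triisopropylsilyloxy, TMS = trimethylsilyl.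

**Route**

Step 1
Reactants: 1 3,5-bis(TBSO)benzaldehyde; 2 trimethylsilylacetylene
Product: 4 (R)-1-[3,5-bis(TBSO)phenyl]-3-TMS-prop-2-yn-1-ol, via methylzinc acetylide 3 (not isolated)
Conditions: Me2Zn (3 equiv), (S,S)-ProPhenol (10 mol %), Ph3PO (20 mol %), toluene, 0 °C
Reagents that add atoms: none
Why: Zinc–ProPhenol asymmetric alkynylation of a non-enolisable aryl aldehyde with a silylacetylene, in which the dinuclear zinc pocket binds aldehyde and alkynyl group and delivers the latter to one carbonyl face, which sets the (R) carbinol that later becomes C3.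

Step 2
Reactants: 4 (R)-1-[3,5-bis(TBSO)phenyl]-3-TMS-prop-2-yn-1-ol
Product: 5 (R)-1-[3,5-bis(TBSO)phenyl]-3-TMS-prop-2-yn-1-yl methanesulfonate
Conditions: MsCl, Et3N, CH2Cl2, −78 °C; used crude and cold
Reagents that add atoms: methanesulfonyl chloride, CS(=O)(=O)Cl
Why: O-Sulfonylation breaks no bond to the stereocentre and so proceeds with retention; the two meta silyloxy groups withdraw inductively and slow benzylic ionisation, and the mesylate is used at once.

Step 3
Reactants: 5 (R)-1-[3,5-bis(TBSO)phenyl]-3-TMS-prop-2-yn-1-yl methanesulfonate; 6 4-(TBSO)benzaldehyde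
Product: 8 (1S,2S)-2-[3,5-bis(TBSO)phenyl]-1-[4-(TBSO)phenyl]-4-TMS-but-3-yn-1-ol (anti), via allenylzinc 7 (not isolated)
Conditions: Pd(OAc)2 (5 mol %), PPh3 (5 mol %), Et2Zn (3 equiv), THF, −78 to −20 °C
Reagents that add atoms: none
Why: Marshall–Tamaru propargylation, in which zerovalent palladium displaces the mesylate anti (SN2′), transmetalation gives the axially defined allenylzinc 7, and its cyclic SE2′ addition to 6 transfers the carbinol chirality to C3 with overall inversion and gives the anti alcohol through a chair-like transition state; the C2 configuration is not critical because C2 is ionised in step 10, so any syn isomer converges.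

Step 4
Reactants: 8 (1S,2S)-2-[3,5-bis(TBSO)phenyl]-1-[4-(TBSO)phenyl]-4-TMS-but-3-yn-1-ol
Product: 9 (1S,2S)-1-(TBSO)-2-[3,5-bis(TBSO)phenyl]-1-[4-(TBSO)phenyl]-4-TMS-but-3-yne
Conditions: TBSOTf, 2,6-lutidine, CH2Cl2, −78 to 0 °C
Reagents that add atoms: tert-butyldimethylsilyl trifluoromethanesulfonate, CC(C)(C)[Si](C)(C)OS(=O)(=O)C(F)(F)F
Why: Silylation with a silyl triflate and a hindered pyridine base protects the hindered carbinol without acid or strong base, so neither stereocentre is at risk and no alkoxide can interfere with ynolate formation.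

Step 5
Reactants: 9 (1S,2S)-1-(TBSO)-2-[3,5-bis(TBSO)phenyl]-1-[4-(TBSO)phenyl]-4-TMS-but-3-yne
Product: 10 (1S,2R)-1-(TBSO)-2-[3,5-bis(TBSO)phenyl]-1-[4-(TBSO)phenyl]but-3-yne (terminal alkyne; the descriptor at C2 changes by the priority rule only)
Conditions: AgNO3 (0.2 equiv), MeOH/H2O/CH2Cl2, rt
Reagents that add atoms: none
Why: Silver-catalysed protodesilylation of the alkynylsilane runs through a silver acetylide under neutral conditions, which spares the aryl and alkyl silyl ethers (carbonate in methanol would cleave the aryl ones) and cannot epimerise C3.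

Step 6
Reactants: 10 (1S,2R)-1-(TBSO)-2-[3,5-bis(TBSO)phenyl]-1-[4-(TBSO)phenyl]but-3-yne
Product: 13 (1S,2S)-1-(TBSO)-2-[3,5-bis(TBSO)phenyl]-1-[4-(TBSO)phenyl]-4-(TIPSO)but-3-yne, via lithium acetylide 11 (not isolated), via lithium ynolate 12 (not isolated)
Conditions: LiHMDS (2.1 equiv), THF, −78 °C; t-BuOOH (1.05 equiv, anhydrous, in decane), −78 to 0 °C; TIPSOTf (1.3 equiv), −78 to 0 °C
Reagents that add atoms: tert-butyl hydroperoxide, CC(C)(C)OO; triisopropylsilyl trifluoromethanesulfonate, CC(C)[Si](C(C)C)(C(C)C)OS(=O)(=O)C(F)(F)F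
Why: Oxidation of a lithium acetylide by lithium tert-butyl peroxide to the lithium ynolate and O-silylation by a bulky silyl triflate is the standard route to triisopropylsiloxyalkynes; the acetylide charge shields the C3–H from deprotonation, so the stereocentre is retained.

Step 7
Reactants: 14 benzofuran-6-ol
Product: 15 6-(TBSO)benzofuran
Conditions: TBSCl, imidazole, DMF, rt
Reagents that add atoms: tert-butyldimethylsilyl chloride, CC(C)(C)[Si](C)(C)Cl
Why: Imidazole-promoted silylation of a phenol is routine and gives an ether that withstands organolithium, heat and dilute acid.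

Step 8
Reactants: 15 6-(TBSO)benzofuran; 16 3-ethoxycyclobut-2-en-1-one
Product: 19 3-[6-(TBSO)benzofuran-2-yl]cyclobut-2-en-1-one, via 2-lithiobenzofuran 17 (not isolated), via cyclobutenolate 18 (not isolated)
Conditions: n-BuLi, THF, −78 °C; 16 (1.1 equiv), −78 °C; then 1 M HCl, 0 °C to rt
Reagents that add atoms: none
Why: Benzofurans lithiate selectively at C2, and 1,2-addition of the aryllithium to the vinylogous ester followed by acid hydrolysis with loss of ethanol and water is a Stork–Danheiser-type transposition that delivers the 3-arylcyclobutenone; the ring methylene is not appreciably acidic because its enolate would be a cyclobutadiene.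

Step 9
Reactants: 19 3-[6-(TBSO)benzofuran-2-yl]cyclobut-2-en-1-one; 13 (1S,2S)-1-(TBSO)-2-[3,5-bis(TBSO)phenyl]-1-[4-(TBSO)phenyl]-4-(TIPSO)but-3-yne
Product: 24 2-{(1S,2S)-1-[3,5-bis(TBSO)phenyl]-2-(TBSO)-2-[4-(TBSO)phenyl]ethyl}-5-[6-(TBSO)benzofuran-2-yl]-3-(TIPSO)phenol, via vinylketene 20 (not isolated), via vinylcyclobutenone 21 (not isolated), via dienylketene 22 (not isolated), via cyclohexadienone 23 (not isolated)
Conditions: 13 (1.0 equiv), 19 (1.3 equiv, added in portions), toluene, 80 °C, then 110 °C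
Reagents that add atoms: none
Why: Danheiser benzannulation: four-electron electrocyclic opening of 19 gives vinylketene 20, whose ketene C=C adds across the electron-rich alkyne 13 in a [2+2] cycloaddition to give 21 (C3a–C4 and C7–C7a), four-electron opening of 21 gives dienylketene 22, six-electron electrocyclisation (C4–C5) gives dienone 23, and tautomerisation gives the phenol. This is the established behaviour of 3-substituted cyclobutenones with triisopropylsiloxyalkynes, which give resorcinol monosilyl ethers. Ring A is the only ring closed, by thermal disrotatory 6π electrocyclisation of the dienylketene. No stereocentre is created, and C2 and C3 are spectators because the conditions are neutral and free of metal, acid and base. The one selectivity needed is the orientation of the [2+2] step, secured by the polarisation of the siloxyalkyne: its nucleophilic β-carbon (C3a) bonds to the ketene carbonyl carbon (C4), which puts the side chain between the two oxygens and the benzofuran meta to both. Once step 10 has removed the silyl groups the oxygens on C4 and C7a are equivalent, so the labels C4/C7a and C5/C7 are interchangeable.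

Step 10
Reactants: 24 2-{(1S,2S)-1-[3,5-bis(TBSO)phenyl]-2-(TBSO)-2-[4-(TBSO)phenyl]ethyl}-5-[6-(TBSO)benzofuran-2-yl]-3-(TIPSO)phenol
Product: 26 (2S,3S)-3-(3,5-dihydroxyphenyl)-6-(6-hydroxybenzofuran-2-yl)-2-(4-hydroxyphenyl)-2,3-dihydrobenzofuran-4-ol (target), via hexaol 25 (not isolated)
Conditions: TBAF (8 equiv), THF, 0 °C to rt, under Ar; then 2 M HCl to pH 1, rt, dilute
Reagents that add atoms: none
Why: Fluoride-mediated silyl ether cleavage followed by acid-catalysed SN1 cycloetherification: the 4-hydroxybenzylic alcohol of 25 ionises to a protonated quinone methide, either of the two equivalent ring A phenols closes the five-membered ring anti to the C3 aryl group, and because ionisation is reversible the thermodynamically preferred 2,3-trans isomer results, so the fixed (S) centre at C3 sets C2 as (S).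

**Compound list**

1 | 3,5-bis(tert-butyldimethylsilyloxy)benzaldehyde | O=Cc1cc(O[Si](C)(C)C(C)(C)C)cc(O[Si](C)(C)C(C)(C)C)c1 | starting material
2 | trimethylsilylacetylene | C#C[Si](C)(C)C | starting material
3 | methyl[(trimethylsilyl)ethynyl]zinc (not isolated) | C[Zn]C#C[Si](C)(C)C | intermediate
4 | (R)-1-[3,5-bis(TBSO)phenyl]-3-(trimethylsilyl)prop-2-yn-1-ol | O[C@H](c1cc(O[Si](C)(C)C(C)(C)C)cc(O[Si](C)(C)C(C)(C)C)c1)C#C[Si](C)(C)C | intermediate
5 | (R)-1-[3,5-bis(TBSO)phenyl]-3-(trimethylsilyl)prop-2-yn-1-yl methanesulfonate | CS(=O)(=O)O[C@H](c1cc(O[Si](C)(C)C(C)(C)C)cc(O[Si](C)(C)C(C)(C)C)c1)C#C[Si](C)(C)C | intermediate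
6 | 4-(tert-butyldimethylsilyloxy)benzaldehyde | O=Cc1ccc(O[Si](C)(C)C(C)(C)C)cc1 | starting material
7 | ethyl{(aS)-3-[3,5-bis(TBSO)phenyl]-1-(trimethylsilyl)propa-1,2-dien-1-yl}zinc (not isolated) | CC(C)(C)[Si](C)(C)Oc1cc(O[Si](C)(C)C(C)(C)C)cc(c1)C([H])=[C@@]=C([Si](C)(C)C)[Zn]CC | intermediate
8 | (1S,2S)-2-[3,5-bis(TBSO)phenyl]-1-[4-(TBSO)phenyl]-4-(trimethylsilyl)but-3-yn-1-ol (anti) | CC(C)(C)[Si](C)(C)Oc1ccc([C@@H](O)[C@@H](c2cc(O[Si](C)(C)C(C)(C)C)cc(O[Si](C)(C)C(C)(C)C)c2)C#C[Si](C)(C)C)cc1 | intermediate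
9 | (1S,2S)-1-(TBSO)-2-[3,5-bis(TBSO)phenyl]-1-[4-(TBSO)phenyl]-4-(trimethylsilyl)but-3-yne | CC(C)(C)[Si](C)(C)Oc1ccc([C@@H](O[Si](C)(C)C(C)(C)C)[C@@H](c2cc(O[Si](C)(C)C(C)(C)C)cc(O[Si](C)(C)C(C)(C)C)c2)C#C[Si](C)(C)C)cc1 | intermediate
10 | (1S,2R)-1-(TBSO)-2-[3,5-bis(TBSO)phenyl]-1-[4-(TBSO)phenyl]but-3-yne | CC(C)(C)[Si](C)(C)Oc1ccc([C@@H](O[Si](C)(C)C(C)(C)C)[C@@H](c2cc(O[Si](C)(C)C(C)(C)C)cc(O[Si](C)(C)C(C)(C)C)c2)C#C)cc1 | intermediate
11 | lithium acetylide of 10, same configuration (not isolated) | CC(C)(C)[Si](C)(C)Oc1ccc([C@@H](O[Si](C)(C)C(C)(C)C)[C@@H](c2cc(O[Si](C)(C)C(C)(C)C)cc(O[Si](C)(C)C(C)(C)C)c2)C#C[Li])cc1 | intermediate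
12 | lithium ynolate derived from 11, same configuration (not isolated) | CC(C)(C)[Si](C)(C)Oc1ccc([C@@H](O[Si](C)(C)C(C)(C)C)[C@@H](c2cc(O[Si](C)(C)C(C)(C)C)cc(O[Si](C)(C)C(C)(C)C)c2)C#CO[Li])cc1 | intermediate
13 | (1S,2S)-1-(TBSO)-2-[3,5-bis(TBSO)phenyl]-1-[4-(TBSO)phenyl]-4-(triisopropylsilyloxy)but-3-yne | CC(C)(C)[Si](C)(C)Oc1ccc([C@@H](O[Si](C)(C)C(C)(C)C)[C@@H](c2cc(O[Si](C)(C)C(C)(C)C)cc(O[Si](C)(C)C(C)(C)C)c2)C#CO[Si](C(C)C)(C(C)C)C(C)C)cc1 | intermediate
14 | benzofuran-6-ol | Oc1ccc2ccoc2c1 | starting material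
15 | 6-(tert-butyldimethylsilyloxy)benzofuran | CC(C)(C)[Si](C)(C)Oc1ccc2ccoc2c1 | intermediate
16 | 3-ethoxycyclobut-2-en-1-one | CCOC1=CC(=O)C1 | starting material
17 | [6-(TBSO)benzofuran-2-yl]lithium (not isolated) | CC(C)(C)[Si](C)(C)Oc1ccc2cc([Li])oc2c1 | intermediate
18 | lithium 3-ethoxy-1-[6-(TBSO)benzofuran-2-yl]cyclobut-2-en-1-olate, racemic (not isolated) | CCOC1=CC(O[Li])(c2cc3ccc(O[Si](C)(C)C(C)(C)C)cc3o2)C1 | intermediate
19 | 3-[6-(TBSO)benzofuran-2-yl]cyclobut-2-en-1-one | CC(C)(C)[Si](C)(C)Oc1ccc2cc(C3=CC(=O)C3)oc2c1 | intermediate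
20 | 3-[6-(TBSO)benzofuran-2-yl]buta-1,3-dien-1-one, the vinylketene (not isolated) | C=C(C=C=O)c1cc2ccc(O[Si](C)(C)C(C)(C)C)cc2o1 | intermediate
21 | [2+2] adduct: 4-{1-[6-(TBSO)benzofuran-2-yl]ethenyl}-3-(TIPSO)cyclobut-2-en-1-one carrying the (1S,2S) side chain on C2, both epimers at C4 of the four-membered ring (not isolated) | CC(C)(C)[Si](C)(C)Oc1ccc([C@@H](O[Si](C)(C)C(C)(C)C)[C@@H](c2cc(O[Si](C)(C)C(C)(C)C)cc(O[Si](C)(C)C(C)(C)C)c2)C2=C(O[Si](C(C)C)(C(C)C)C(C)C)C(C(=C)c3cc4ccc(O[Si](C)(C)C(C)(C)C)cc4o3)C2=O)cc1 | intermediate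
22 | dienylketene from ring opening of 21, drawn as the isomer that can cyclise (not isolated) | CC(C)(C)[Si](C)(C)Oc1ccc([C@@H](O[Si](C)(C)C(C)(C)C)[C@@H](c2cc(O[Si](C)(C)C(C)(C)C)cc(O[Si](C)(C)C(C)(C)C)c2)C(=C=O)/C(O[Si](C(C)C)(C(C)C)C(C)C)=C\C(=C)c2cc3ccc(O[Si](C)(C)C(C)(C)C)cc3o2)cc1 | intermediate
23 | cyclohexa-2,4-dien-1-one from 6π closure of 22 (not isolated) | CC(C)(C)[Si](C)(C)Oc1ccc([C@@H](O[Si](C)(C)C(C)(C)C)[C@@H](c2cc(O[Si](C)(C)C(C)(C)C)cc(O[Si](C)(C)C(C)(C)C)c2)C2=C(O[Si](C(C)C)(C(C)C)C(C)C)C=C(c3cc4ccc(O[Si](C)(C)C(C)(C)C)cc4o3)CC2=O)cc1 | intermediate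
24 | 2-{(1S,2S)-1-[3,5-bis(TBSO)phenyl]-2-(TBSO)-2-[4-(TBSO)phenyl]ethyl}-5-[6-(TBSO)benzofuran-2-yl]-3-(triisopropylsilyloxy)phenol | CC(C)(C)[Si](C)(C)Oc1ccc([C@@H](O[Si](C)(C)C(C)(C)C)[C@@H](c2cc(O[Si](C)(C)C(C)(C)C)cc(O[Si](C)(C)C(C)(C)C)c2)c2c(O)cc(-c3cc4ccc(O[Si](C)(C)C(C)(C)C)cc4o3)cc2O[Si](C(C)C)(C(C)C)C(C)C)cc1 | intermediate
25 | 2-[(1S,2S)-1-(3,5-dihydroxyphenyl)-2-hydroxy-2-(4-hydroxyphenyl)ethyl]-5-(6-hydroxybenzofuran-2-yl)benzene-1,3-diol (not isolated) | Oc1ccc([C@@H](O)[C@@H](c2cc(O)cc(O)c2)c2c(O)cc(-c3cc4ccc(O)cc4o3)cc2O)cc1 | intermediate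
26 | (2S,3S)-3-(3,5-dihydroxyphenyl)-6-(6-hydroxybenzofuran-2-yl)-2-(4-hydroxyphenyl)-2,3-dihydrobenzofuran-4-ol (2,3-trans) | Oc1ccc([C@H]2Oc3cc(-c4cc5ccc(O)cc5o4)cc(O)c3[C@@H]2c2cc(O)cc(O)c2)cc1 | target

**Step count and risks**

Total steps: 10. Longest linear sequence: 8 steps (steps 1–6, 9, 10). The cyclobutenone branch is 2 steps (7, 8).

Steps most likely to fail:

Step 9. The bimolecular [2+2] capture may be too slow. Alkyne 13 is branched at the propargylic carbon and carries two bulky aryl units, so at the temperature needed to open 19 the vinylketene 20 may oligomerise, re-close or acylate the phenol of 24 instead. The fallback generates 20 irreversibly at room temperature by photochemical Wolff rearrangement and keeps the same three bonds. It sets out from silyl ether 15 and siloxyalkyne 13 and returns at 24. Compound 15 is lithiated (n-BuLi) and transmetalated with ZnCl2 to [6-(TBSO)benzofuran-2-yl]zinc chloride F1. Negishi coupling of this with 3-bromobut-3-en-2-one (Pd(PPh3)4) gives the α-aryl enone 3-[6-(TBSO)benzofuran-2-yl]but-3-en-2-one F2. Detrifluoroacetylative diazo transfer (LiHMDS, CF3CO2CH2CF3; then MsN3, Et3N) gives the diazo ketone 1-diazo-3-[6-(TBSO)benzofuran-2-yl]but-3-en-2-one F3. Irradiation of F3 with 13 (300 nm, ClCH2CH2Cl, rt), then warming to 80 °C, should lead through 20, 21, 22 and 23 to 24.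

Step 3. Enantiomeric purity may be lost before the C–C bond forms: the benzylic, propargylic mesylate 5 can ionise, and the allenylpalladium species can racemise by a second SN2′ attack of zerovalent palladium if transmetalation lags. The fallback replaces the transient allenylmetal by an isolable, configurationally stable allenylboronate. It sets out from alcohol 4 and returns at alcohol 8. Acylation of 4 with methyl chloroformate and pyridine gives (R)-1-[3,5-bis(TBSO)phenyl]-3-TMS-prop-2-yn-1-yl methyl carbonate F4. Copper-catalysed anti SN2′ borylation (CuCl, NaOt-Bu, Xantphos, B2pin2, THF) gives the allenylboronate 2-{(aR)-3-[3,5-bis(TBSO)phenyl]-1-TMS-propa-1,2-dien-1-yl}-4,4,5,5-tetramethyl-1,3,2-dioxaborolane F5. Heating F5 with aldehyde 6 in toluene (cyclic six-membered allenylboration, anti-selective, same sense of chirality transfer) and aqueous work-up should give 8.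

Step 8. The addition–transposition may not be clean: the strained cyclobutenolate 18 can ring-open on warming, and 19 can oligomerise during the acidic hydrolysis. The fallback builds the four-membered ring by ketene–alkyne cycloaddition instead. It sets out from silyl ether 15 and returns at cyclobutenone 19. Lithiation of 15 and quenching with DMF gives 6-(TBSO)benzofuran-2-carbaldehyde F6. Colvin rearrangement (TMSCHN2, LDA, THF, −78 °C to rt) gives 2-ethynyl-6-(TBSO)benzofuran F7. [2+2] Cycloaddition with dichloroketene (Cl3CCOCl, zinc–copper couple, Et2O) gives 4,4-dichloro-3-[6-(TBSO)benzofuran-2-yl]cyclobut-2-en-1-one F8. Reductive dechlorination (Zn, AcOH, TMEDA, EtOH) gives 19.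

Further compounds
F1 | step 9 | [6-(TBSO)benzofuran-2-yl]zinc chloride | CC(C)(C)[Si](C)(C)Oc1ccc2cc([Zn]Cl)oc2c1
F2 | step 9 | 3-[6-(TBSO)benzofuran-2-yl]but-3-en-2-one | CC(=O)C(=C)c1cc2ccc(O[Si](C)(C)C(C)(C)C)cc2o1
F3 | step 9 | 1-diazo-3-[6-(TBSO)benzofuran-2-yl]but-3-en-2-one | [N-]=[N+]=CC(=O)C(=C)c1cc2ccc(O[Si](C)(C)C(C)(C)C)cc2o1
F4 | step 3 | (R)-1-[3,5-bis(TBSO)phenyl]-3-(trimethylsilyl)prop-2-yn-1-yl methyl carbonate | COC(=O)O[C@H](c1cc(O[Si](C)(C)C(C)(C)C)cc(O[Si](C)(C)C(C)(C)C)c1)C#C[Si](C)(C)C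
F5 | step 3 | 2-{(aR)-3-[3,5-bis(TBSO)phenyl]-1-(trimethylsilyl)propa-1,2-dien-1-yl}-4,4,5,5-tetramethyl-1,3,2-dioxaborolane | CC(C)(C)[Si](C)(C)Oc1cc(O[Si](C)(C)C(C)(C)C)cc(c1)C([H])=[C@@]=C([Si](C)(C)C)B1OC(C)(C)C(C)(C)O1
F6 | step 8 | 6-(TBSO)benzofuran-2-carbaldehyde | CC(C)(C)[Si](C)(C)Oc1ccc2cc(C=O)oc2c1
F7 | step 8 | 2-ethynyl-6-(TBSO)benzofuran | CC(C)(C)[Si](C)(C)Oc1ccc2cc(C#C)oc2c1
F8 | step 8 | 4,4-dichloro-3-[6-(TBSO)benzofuran-2-yl]cyclobut-2-en-1-one | CC(C)(C)[Si](C)(C)Oc1ccc2cc(C3=CC(=O)C3(Cl)Cl)oc2c1
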